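## Retrosynthetic overview (numbers as in the forward route)

1. Target 13 ⇐ protected flavonol 11 by hydrogenolysis of four benzyl ethers and desilylation.
2. 11 ⇐ aldehyde 8 + acetophenone 9: Claisen–Schmidt condensation, then Algar–Flynn–Oyamada closure of the pyranone C–O bond (second ring formed).
3. 8 ⇐ 7 by benzylation; 7 ⇐ hydroxystilbene 6 by the key step, a chiral Brønsted acid catalysed C–O ring closure through a p-quinone methide. It builds the dihydrofuran ring first and sets C2 and C3 together.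
4. 6 ⇐ alkyne 3 + bromocatechol aldehyde 4 (one-pot hydrostannation/Stille); 3 ⇐ 1 + 2 (Sonogashira).

Assumption: 1, 2, 4 and 9 are purchased; the acid of step 3 is used as whichever enantiomer gives the (2R,3S) product.

## Route

Step 1
Reactants: 1 4-iodo-2-methoxyphenol; 2 tert-butyldimethyl(prop-2-yn-1-yloxy)silane
Product: 3 4-{3-[(tert-butyldimethylsilyl)oxy]prop-1-yn-1-yl}-2-methoxyphenol
Conditions: PdCl2(PPh3)2 (2 mol%), CuI (4 mol%), Et3N, THF, rt
Reagents that add atoms: none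
Why: Sonogashira coupling of an aryl iodide with a terminal alkyne, which tolerates the free phenol and the silyl ether.

Step 2
Reactants: 3 4-{3-[(tert-butyldimethylsilyl)oxy]prop-1-yn-1-yl}-2-methoxyphenol; 4 3-bromo-4,5-dihydroxybenzaldehyde
Product: 6 3-[(1Z)-3-[(tert-butyldimethylsilyl)oxy]-1-(4-hydroxy-3-methoxyphenyl)prop-1-en-2-yl]-4,5-dihydroxybenzaldehyde, via vinylstannane 5 (not isolated)
Conditions: Bu3SnH (1.1 equiv, slow addition), PdCl2(PPh3)2 (3 mol%), THF, 0 °C to rt; then 4, Pd(PtBu3)2 (5 mol%), CuI (10 mol%), DMF, 60 °C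
Reagents that add atoms: none
Why: Pd-catalysed syn-hydrostannation should put tin on the alkyne carbon next to CH2OTBS (hydride goes to the carbon polarised by the electron-rich aryl group and β to the propargylic oxygen), and the Cu-assisted Stille coupling then replaces tin by the aryl group with retention; the alkene geometry is not carried beyond step 3.

Step 3
Reactants: 6 3-[(1Z)-3-[(tert-butyldimethylsilyl)oxy]-1-(4-hydroxy-3-methoxyphenyl)prop-1-en-2-yl]-4,5-dihydroxybenzaldehyde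
Product: 7 (2R,3S)-3-{[(tert-butyldimethylsilyl)oxy]methyl}-7-hydroxy-2-(4-hydroxy-3-methoxyphenyl)-2,3-dihydro-1-benzofuran-5-carbaldehyde
Conditions: 3,3'-bis(2,4,6-triisopropylphenyl)-H8-BINOL N-triflylphosphoramide (5 mol%, one enantiomer), PhMe/CH2Cl2 4:1, 4 Å MS, −20 °C to 0 °C
Reagents that add atoms: none
Why: Proposed new method: an enantioselective cycloisomerisation in which the confined chiral acid, hydrogen-bonded to the catechol OH next to the alkene, protonates the 4-hydroxystilbene at the carbon bearing CH2OTBS (made nucleophilic by the para-OH of the guaiacyl ring, while the formyl-deactivated ring cannot stabilise the alternative cation) to give a phosphoramidate-bound p-quinone methide, whose benzylic carbon is then captured 5-exo by that same catechol oxygen inside the chiral ion pair, so protonation sets C3 (S) and the trans C–O closure (kinetically and thermodynamically preferred, aryl anti to CH2OTBS) sets C2 (R); the poorly basic, bulky silyl ether suppresses ionisation of the allylic oxygen; the closest known reaction types are chiral phosphoric acid catalysed additions to p-quinone methides generated in situ and chiral Brønsted acid catalysed intramolecular hydroalkoxylation of alkenes.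

Step 4
Reactants: 7 (2R,3S)-3-{[(tert-butyldimethylsilyl)oxy]methyl}-7-hydroxy-2-(4-hydroxy-3-methoxyphenyl)-2,3-dihydro-1-benzofuran-5-carbaldehyde
Product: 8 (2R,3S)-7-(benzyloxy)-2-[4-(benzyloxy)-3-methoxyphenyl]-3-{[(tert-butyldimethylsilyl)oxy]methyl}-2,3-dihydro-1-benzofuran-5-carbaldehyde
Conditions: BnBr (2.3 equiv), K2CO3, DMF, 0 °C to rt
Reagents that add atoms: benzyl bromide BrCc1ccccc1
Why: Williamson etherification of the two phenols touches no stereocentre, and capping the guaiacyl oxygen removes the quinone methide pathway for ring opening in the basic step that follows.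

Step 5
Reactants: 8 (2R,3S)-7-(benzyloxy)-2-[4-(benzyloxy)-3-methoxyphenyl]-3-{[(tert-butyldimethylsilyl)oxy]methyl}-2,3-dihydro-1-benzofuran-5-carbaldehyde; 9 1-[2,4-bis(benzyloxy)-6-hydroxyphenyl]ethan-1-one
Product: 11 5,7-bis(benzyloxy)-2-[(2R,3S)-7-(benzyloxy)-2-[4-(benzyloxy)-3-methoxyphenyl]-3-{[(tert-butyldimethylsilyl)oxy]methyl}-2,3-dihydro-1-benzofuran-5-yl]-3-hydroxy-4H-chromen-4-one, via chalcone 10 (not isolated)
Conditions: KOH (50% aq), EtOH/THF, rt, 36 h; then 30% H2O2, 0 °C to rt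
Reagents that add atoms: hydrogen peroxide OO
Why: Claisen–Schmidt condensation gives the 2'-hydroxychalcone, and the Algar–Flynn–Oyamada reaction closes the pyranone C–O bond from the phenoxide while H2O2 supplies the 3-OH; C2 and C3 of the benzofuran carry no acidic hydrogen and are untouched.

Step 6
Reactants: 11 5,7-bis(benzyloxy)-2-[(2R,3S)-7-(benzyloxy)-2-[4-(benzyloxy)-3-methoxyphenyl]-3-{[(tert-butyldimethylsilyl)oxy]methyl}-2,3-dihydro-1-benzofuran-5-yl]-3-hydroxy-4H-chromen-4-one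
Product: 13 2,3-dehydrosilychristin, 2-[(2R,3S)-7-hydroxy-2-(4-hydroxy-3-methoxyphenyl)-3-(hydroxymethyl)-2,3-dihydro-1-benzofuran-5-yl]-3,5,7-trihydroxy-4H-chromen-4-one, via silyl ether 12 (not isolated)
Conditions: H2 (1 atm), 10% Pd/C, EtOAc/MeOH, rt; filter; then 1 M aq HCl, THF/MeOH, rt
Reagents that add atoms: none
Why: Hydrogenolysis removes the four benzyl ethers under neutral conditions that leave the flavonol double bond and the cyclic benzylic ether intact, and brief dilute acid then cleaves the primary silyl ether without opening the dihydrobenzofuran.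

## Compound list

1 | 4-iodo-2-methoxyphenol | COc1cc(I)ccc1O | starting material
2 | tert-butyldimethyl(prop-2-yn-1-yloxy)silane | C#CCO[Si](C)(C)C(C)(C)C | starting material
3 | 4-{3-[(tert-butyldimethylsilyl)oxy]prop-1-yn-1-yl}-2-methoxyphenol | COc1cc(C#CCO[Si](C)(C)C(C)(C)C)ccc1O | intermediate
4 | 3-bromo-4,5-dihydroxybenzaldehyde | O=Cc1cc(O)c(O)c(Br)c1 | starting material
5 | 4-[(1E)-3-[(tert-butyldimethylsilyl)oxy]-2-(tributylstannyl)prop-1-en-1-yl]-2-methoxyphenol | COc1cc(/C=C(\CO[Si](C)(C)C(C)(C)C)[Sn](CCCC)(CCCC)CCCC)ccc1O | intermediate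
6 | 3-[(1Z)-3-[(tert-butyldimethylsilyl)oxy]-1-(4-hydroxy-3-methoxyphenyl)prop-1-en-2-yl]-4,5-dihydroxybenzaldehyde | COc1cc(/C=C(\CO[Si](C)(C)C(C)(C)C)c2cc(C=O)cc(O)c2O)ccc1O | intermediate
7 | (2R,3S)-3-{[(tert-butyldimethylsilyl)oxy]methyl}-7-hydroxy-2-(4-hydroxy-3-methoxyphenyl)-2,3-dihydro-1-benzofuran-5-carbaldehyde | COc1cc([C@@H]2Oc3c(O)cc(C=O)cc3[C@H]2CO[Si](C)(C)C(C)(C)C)ccc1O | intermediate
8 | (2R,3S)-7-(benzyloxy)-2-[4-(benzyloxy)-3-methoxyphenyl]-3-{[(tert-butyldimethylsilyl)oxy]methyl}-2,3-dihydro-1-benzofuran-5-carbaldehyde | COc1cc([C@@H]2Oc3c(OCc4ccccc4)cc(C=O)cc3[C@H]2CO[Si](C)(C)C(C)(C)C)ccc1OCc1ccccc1 | intermediate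
9 | 1-[2,4-bis(benzyloxy)-6-hydroxyphenyl]ethan-1-one | CC(=O)c1c(O)cc(OCc2ccccc2)cc1OCc1ccccc1 | starting material
10 | (2E)-3-[(2R,3S)-7-(benzyloxy)-2-[4-(benzyloxy)-3-methoxyphenyl]-3-{[(tert-butyldimethylsilyl)oxy]methyl}-2,3-dihydro-1-benzofuran-5-yl]-1-[2,4-bis(benzyloxy)-6-hydroxyphenyl]prop-2-en-1-one | COc1cc([C@@H]2Oc3c(OCc4ccccc4)cc(/C=C/C(=O)c4c(O)cc(OCc5ccccc5)cc4OCc4ccccc4)cc3[C@H]2CO[Si](C)(C)C(C)(C)C)ccc1OCc1ccccc1 | intermediate
11 | 5,7-bis(benzyloxy)-2-[(2R,3S)-7-(benzyloxy)-2-[4-(benzyloxy)-3-methoxyphenyl]-3-{[(tert-butyldimethylsilyl)oxy]methyl}-2,3-dihydro-1-benzofuran-5-yl]-3-hydroxy-4H-chromen-4-one | COc1cc([C@@H]2Oc3c(OCc4ccccc4)cc(-c4oc5cc(OCc6ccccc6)cc(OCc6ccccc6)c5c(=O)c4O)cc3[C@H]2CO[Si](C)(C)C(C)(C)C)ccc1OCc1ccccc1 | intermediate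
12 | 2-[(2R,3S)-3-{[(tert-butyldimethylsilyl)oxy]methyl}-7-hydroxy-2-(4-hydroxy-3-methoxyphenyl)-2,3-dihydro-1-benzofuran-5-yl]-3,5,7-trihydroxy-4H-chromen-4-one | COc1cc([C@@H]2Oc3c(O)cc(-c4oc5cc(O)cc(O)c5c(=O)c4O)cc3[C@H]2CO[Si](C)(C)C(C)(C)C)ccc1O | intermediate
13 | 2,3-dehydrosilychristin, 2-[(2R,3S)-7-hydroxy-2-(4-hydroxy-3-methoxyphenyl)-3-(hydroxymethyl)-2,3-dihydro-1-benzofuran-5-yl]-3,5,7-trihydroxy-4H-chromen-4-one | COc1cc([C@@H]2Oc3c(O)cc(-c4oc5cc(O)cc(O)c5c(=O)c4O)cc3[C@H]2CO)ccc1O | target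

## Step count

Total steps: 6. Longest linear sequence: 6 (1 → 3 → 6 → 7 → 8 → 11 → 13).

## Three steps most likely to fail

**Step 3 (the proposed new reaction).** The risks are low enantioselectivity, competing protonation at the other alkene carbon, and erosion by reversible ring opening if the reaction is left too long. The fallback sets out from 6 and uses known chemistry. Compound 6 is cyclised with an achiral acid (diphenyl phosphate, 10 mol%, CH2Cl2, rt), the acid-promoted quinone methide cyclisation known from hydroxystilbene and lignan chemistry. This gives the racemic trans product, that is 7 together with its enantiomer (2S,3R)-3-{[(tert-butyldimethylsilyl)oxy]methyl}-7-hydroxy-2-(4-hydroxy-3-methoxyphenyl)-2,3-dihydro-1-benzofuran-5-carbaldehyde F3. The two are separated by preparative SFC on a chiral stationary phase, and the route is rejoined at 7.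

**Step 2 (one-pot hydrostannation/Stille).** The risks are a regioisomeric stannane and slow coupling of the hindered α-substituted vinylstannane with the unprotected bromocatechol (protodestannylation). The fallback sets out from 5, now isolated and freed from its regioisomer by chromatography. Iododestannylation (I2, CH2Cl2, 0 °C, retention) gives 4-[(1E)-3-[(tert-butyldimethylsilyl)oxy]-2-iodoprop-1-en-1-yl]-2-methoxyphenol F1. Miyaura borylation (B2pin2, Pd(dppf)Cl2, KOAc, dioxane, 80 °C) gives 4-[(1Z)-3-[(tert-butyldimethylsilyl)oxy]-2-(4,4,5,5-tetramethyl-1,3,2-dioxaborolan-2-yl)prop-1-en-1-yl]-2-methoxyphenol F2. A Suzuki coupling of this boronate with 4 (SPhos Pd G3, K3PO4, dioxane/H2O, 60 °C, degassed) replaces the slow tin transmetalation and comes back to the route at 6.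

**Step 5 (one-pot Claisen–Schmidt/Algar–Flynn–Oyamada).** The risk is aurone formation, which the 6'-alkoxy group favours. The fallback sets out from chalcone 10, isolated before peroxide is added, and goes through the dihydroflavonol.
- The 2'-OH is capped (MOMCl, NaH, THF, 0 °C) to give (2E)-3-[(2R,3S)-7-(benzyloxy)-2-[4-(benzyloxy)-3-methoxyphenyl]-3-{[(tert-butyldimethylsilyl)oxy]methyl}-2,3-dihydro-1-benzofuran-5-yl]-1-[2,4-bis(benzyloxy)-6-(methoxymethoxy)phenyl]prop-2-en-1-one F4.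
- Weitz–Scheffer epoxidation (H2O2, NaOH, MeOH/THF) gives the trans-epoxide of that enone, as both diastereomers, F5.
- HCl in MeOH/THF at 55 °C removes the MOM and silyl groups and lets the freed phenol open the epoxide, giving 5,7-bis(benzyloxy)-2-[(2R,3S)-7-(benzyloxy)-2-[4-(benzyloxy)-3-methoxyphenyl]-3-(hydroxymethyl)-2,3-dihydro-1-benzofuran-5-yl]-3-hydroxychroman-4-one (2,3-trans, both diastereomers) F6.
- Hydrogenolysis (H2, Pd/C) gives silychristin A mixed with its (2S,3S)-diastereomer F7.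
- The known base-mediated aerobic dehydrogenation of silychristin (O2, pyridine, 95 °C) converts both diastereomers into the same flavonol and comes back to the route at 13.

## Further compounds

F1 | step 2 | 4-[(1E)-3-[(tert-butyldimethylsilyl)oxy]-2-iodoprop-1-en-1-yl]-2-methoxyphenol | COc1cc(/C=C(\CO[Si](C)(C)C(C)(C)C)I)ccc1O
F2 | step 2 | 4-[(1Z)-3-[(tert-butyldimethylsilyl)oxy]-2-(4,4,5,5-tetramethyl-1,3,2-dioxaborolan-2-yl)prop-1-en-1-yl]-2-methoxyphenol | COc1cc(/C=C(\CO[Si](C)(C)C(C)(C)C)B2OC(C)(C)C(C)(C)O2)ccc1O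
F3 | step 3 | (2S,3R)-3-{[(tert-butyldimethylsilyl)oxy]methyl}-7-hydroxy-2-(4-hydroxy-3-methoxyphenyl)-2,3-dihydro-1-benzofuran-5-carbaldehyde | COc1cc([C@H]2Oc3c(O)cc(C=O)cc3[C@@H]2CO[Si](C)(C)C(C)(C)C)ccc1O
F4 | step 5 | (2E)-3-[(2R,3S)-7-(benzyloxy)-2-[4-(benzyloxy)-3-methoxyphenyl]-3-{[(tert-butyldimethylsilyl)oxy]methyl}-2,3-dihydro-1-benzofuran-5-yl]-1-[2,4-bis(benzyloxy)-6-(methoxymethoxy)phenyl]prop-2-en-1-one | COc1cc([C@@H]2Oc3c(OCc4ccccc4)cc(/C=C/C(=O)c4c(OCOC)cc(OCc5ccccc5)cc4OCc4ccccc4)cc3[C@H]2CO[Si](C)(C)C(C)(C)C)ccc1OCc1ccccc1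
F5 | step 5 | trans-epoxide of F4 (both epoxide diastereomers; benzofuran 2R,3S) | COc1cc([C@@H]2Oc3c(OCc4ccccc4)cc(C4OC4C(=O)c4c(OCOC)cc(OCc5ccccc5)cc4OCc4ccccc4)cc3[C@H]2CO[Si](C)(C)C(C)(C)C)ccc1OCc1ccccc1
F6 | step 5 | 5,7-bis(benzyloxy)-2-[(2R,3S)-7-(benzyloxy)-2-[4-(benzyloxy)-3-methoxyphenyl]-3-(hydroxymethyl)-2,3-dihydro-1-benzofuran-5-yl]-3-hydroxychroman-4-one (2,3-trans, (2R,3R)/(2S,3S) mixture) | COc1cc([C@@H]2Oc3c(OCc4ccccc4)cc(C4Oc5cc(OCc6ccccc6)cc(OCc6ccccc6)c5C(=O)C4O)cc3[C@H]2CO)ccc1OCc1ccccc1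
F7 | step 5 | silychristin A mixed with its (2S,3S)-diastereomer (2,3-trans dihydroflavonol; benzofuran 2R,3S) | COc1cc([C@@H]2Oc3c(O)cc(C4Oc5cc(O)cc(O)c5C(=O)C4O)cc3[C@H]2CO)ccc1O
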